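**Retrosynthetic overview**

1. The last C–C bond is lactone C3–CH2 (to the benzofuran ring), made by trans-selective alkylation of the enolate of β-substituted lactone 29 with benzylic bromide 14; three silyl and three benzyl groups are then removed.
2. The dihydrofuran ring (benzofuran numbering O1, C2, C3, C3a–C7a) is closed in one flask from E γ-aryl allylboronate 4 and aldehyde 5: catalytic asymmetric allylboration makes C2–C3, and SNAr of the new alkoxide on C7a–F makes O1–C7a.
3. Enabling feature: C5 of the benzofuran benzene ring, the carbon that carries the lactone-bound CH2, is para to C7a. It is carried as a methyl ester that activates C7a–F and later becomes the CH2Br handle. The C3 hydroxymethyl carbon is carried as a vinyl group, so that C3 is the γ-carbon of an allylboron reagent (later ozonolysis, equilibration of C3 to trans, reduction).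
4. The open 1,3-diol arm on the other guaiacyl ring comes from the same allylboration, with the same aldehyde and catalyst, on a ring that has benzyloxy in place of fluorine, so it stops at the anti homoallylic alcohol.
5. Ring order: the butyrolactone ring is closed within its own fragment (Stobbe condensation, rhodium-catalysed asymmetric hydrogenation, reduction–lactonisation, step 13), the dihydrofuran ring in step 4; all four benzene rings are bought.

Key step: step 4

Assumption: the sense of induction of the phosphoric acid (steps 4 and 16) and of the rhodium–bisphosphine catalyst (step 12) is taken from the closest simple substrates; if either runs the other way, the enantiomeric catalyst is used and nothing else changes.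

**Route**

Step 1
Reactants: 1 methyl 4-fluoro-3-methoxybenzoate
Product: 2 methyl 4-fluoro-3-methoxy-5-(4,4,5,5-tetramethyl-1,3,2-dioxaborolan-2-yl)benzoate
Conditions: [Ir(OMe)(cod)]2 (1.5 mol %), 4,4'-di-tert-butyl-2,2'-bipyridine (3 mol %), B2pin2 (1.0 equiv), THF, 80 °C
Reagents that add atoms: bis(pinacolato)diboron, CC1(C)OB(OC1(C)C)B1OC(C)(C)C(C)(C)O1
Why: Iridium-catalysed aromatic C–H borylation is sterically controlled and accepts a C–H next to fluorine, so boron should enter C5, the only position not flanked by the ester or the methoxy group.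

Step 2
Reactants: 2 methyl 4-fluoro-3-methoxy-5-(4,4,5,5-tetramethyl-1,3,2-dioxaborolan-2-yl)benzoate
Product: 3 methyl 3-ethenyl-4-fluoro-5-methoxybenzoate
Conditions: vinyl bromide (1 M in THF, 2 equiv), Pd(dppf)Cl2 (3 mol %), K3PO4 (aq), THF, 60 °C, sealed tube
Reagents that add atoms: vinyl bromide, C=CBr
Why: Suzuki–Miyaura coupling of the arylboronate with vinyl bromide should give the styrene, the aryl fluoride and the ester being inert to the mild aqueous base.

Step 3
Reactants: 3 methyl 3-ethenyl-4-fluoro-5-methoxybenzoate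
Product: 4 methyl 4-fluoro-3-methoxy-5-[(1E)-3-(4,4,5,5-tetramethyl-1,3,2-dioxaborolan-2-yl)prop-1-en-1-yl]benzoate
Conditions: allylboronic acid pinacol ester (3 equiv), second-generation Hoveyda–Grubbs catalyst RuCl2(H2IMes)(=CH-C6H4-2-OiPr) (5 mol %), CH2Cl2, 40 °C
Reagents that add atoms: allylboronic acid pinacol ester, C=CCB1OC(C)(C)C(C)(C)O1
Why: Olefin cross-metathesis of a styrene with excess allylboronate loses ethene and should give the thermodynamically preferred E γ-aryl allylboronate.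

Step 4
Reactants: 4 methyl 4-fluoro-3-methoxy-5-[(1E)-3-(4,4,5,5-tetramethyl-1,3,2-dioxaborolan-2-yl)prop-1-en-1-yl]benzoate, 5 4-(benzyloxy)-3-methoxybenzaldehyde
Product: 7 methyl (2S,3R)-2-[4-(benzyloxy)-3-methoxyphenyl]-3-ethenyl-7-methoxy-2,3-dihydro-1-benzofuran-5-carboxylate (2,3-cis), via homoallyl borate 6 (not isolated)
Conditions: 4 (1.15 equiv), 5 (1.0 equiv), (S)-3,3'-bis(2,4,6-triisopropylphenyl)-1,1'-binaphthyl-2,2'-diyl hydrogen phosphate [(S)-TRIP] (5 mol %), 4 Å molecular sieves, toluene, −30 → 0 °C; then KOtBu (1.3 equiv), THF, 0 → 25 °C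
Reagents that add atoms: none
Why: In a chair-like six-membered transition state, with the phosphoric acid hydrogen-bonded to a boronate oxygen and to the formyl hydrogen, the γ-carbon of E allylboronate 4 adds to the Si face of aldehyde 5 and forms C2–C3, giving borate 6 with C2 (S) set by the catalyst and the C2/C3 anti relation set by the E geometry (γ-aryl group pseudo-equatorial). tert-Butoxide then adds to boron and releases the potassium alkoxide, which attacks C7a in a 5-exo-trig addition–elimination (SNAr) through a Meisenheimer intermediate stabilised by the para C5 ester, expels fluoride, and so forms O1–C7a and closes the dihydrofuran ring with both stereocentres retained (anti adduct gives the 2,3-cis ring). The closest known reaction types are the chiral phosphoric acid-catalysed allyl- and crotylboration of aryl aldehydes with pinacol boronates and the base-mediated intramolecular etherification of para-acyl fluoroarenes. The step needs enantiofacial control at the aldehyde, which the catalyst supplies, and needs the alkoxide to attack C7a and not the ester or C7, which the five-membered closure and the single leaving group para to the ester secure. The C3 configuration need not be controlled here because step 6 equilibrates it, so any minor syn adduct converges on the same product. The aldehyde is the limiting component so that none remains when the basic allylborate is formed.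

Step 5
Reactants: 7 methyl (2S,3R)-2-[4-(benzyloxy)-3-methoxyphenyl]-3-ethenyl-7-methoxy-2,3-dihydro-1-benzofuran-5-carboxylate
Product: 9 methyl (2S,3R)-2-[4-(benzyloxy)-3-methoxyphenyl]-3-formyl-7-methoxy-2,3-dihydro-1-benzofuran-5-carboxylate (2,3-cis), via secondary ozonide 8 (not isolated)
Conditions: O3, CH2Cl2, −78 °C (to first persistent blue); PPh3, −78 → 25 °C; aqueous work-up
Reagents that add atoms: ozone, [O-][O+]=O
Why: Ozonolysis with reductive work-up should cleave the terminal alkene, which reacts far faster than the alkoxyarenes, to the C3 aldehyde without touching C2.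

Step 6
Reactants: 9 methyl (2S,3R)-2-[4-(benzyloxy)-3-methoxyphenyl]-3-formyl-7-methoxy-2,3-dihydro-1-benzofuran-5-carboxylate
Product: 11 methyl (2S,3R)-2-[4-(benzyloxy)-3-methoxyphenyl]-3-(hydroxymethyl)-7-methoxy-2,3-dihydro-1-benzofuran-5-carboxylate (2,3-trans), via trans aldehyde 10 (not isolated)
Conditions: DBU (0.2 equiv), CH2Cl2, 25 °C; then MeOH, NaBH4, 0 °C
Reagents that add atoms: none
Why: Base-catalysed epimerisation through the aldehyde enolate should move C3 to the more stable 2,3-trans arrangement (ring opening by β-elimination of O1 is the reverse of a disfavoured 5-endo-trig closure), and borohydride reduction of the aldehyde then fixes it as the hydroxymethyl group.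

Step 7
Reactants: 11 methyl (2S,3R)-2-[4-(benzyloxy)-3-methoxyphenyl]-3-(hydroxymethyl)-7-methoxy-2,3-dihydro-1-benzofuran-5-carboxylate
Product: 12 methyl (2S,3R)-2-[4-(benzyloxy)-3-methoxyphenyl]-3-{[(tert-butyldimethylsilyl)oxy]methyl}-7-methoxy-2,3-dihydro-1-benzofuran-5-carboxylate
Conditions: TBSCl, imidazole, DMF, 25 °C
Reagents that add atoms: tert-butyldimethylsilyl chloride, CC(C)(C)[Si](C)(C)Cl
Why: Silyl ether formation protects the primary alcohol so that the two hydroxymethyl groups stay distinguishable in steps 8 and 9.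

Step 8
Reactants: 12 methyl (2S,3R)-2-[4-(benzyloxy)-3-methoxyphenyl]-3-{[(tert-butyldimethylsilyl)oxy]methyl}-7-methoxy-2,3-dihydro-1-benzofuran-5-carboxylate
Product: 13 [(2S,3R)-2-[4-(benzyloxy)-3-methoxyphenyl]-3-{[(tert-butyldimethylsilyl)oxy]methyl}-7-methoxy-2,3-dihydro-1-benzofuran-5-yl]methanol
Conditions: LiAlH4, THF, 0 °C
Reagents that add atoms: none
Why: Hydride reduction of the aryl ester, whose activating role ended in step 4, should give the benzylic alcohol while silyl and benzyl ethers are inert.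

Step 9
Reactants: 13 [(2S,3R)-2-[4-(benzyloxy)-3-methoxyphenyl]-3-{[(tert-butyldimethylsilyl)oxy]methyl}-7-methoxy-2,3-dihydro-1-benzofuran-5-yl]methanol
Product: 14 (2S,3R)-2-[4-(benzyloxy)-3-methoxyphenyl]-5-(bromomethyl)-3-{[(tert-butyldimethylsilyl)oxy]methyl}-7-methoxy-2,3-dihydro-1-benzofuran
Conditions: CBr4, PPh3, CH2Cl2, 0 °C; used at once
Reagents that add atoms: carbon tetrabromide, BrC(Br)(Br)Br
Why: The Appel reaction converts the benzylic alcohol into the bromide under neutral conditions that the silyl ether and the benzylic aryl ether should tolerate.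

Step 10
Reactants: 15 3-bromo-4-hydroxy-5-methoxybenzaldehyde (5-bromovanillin)
Product: 16 4-(benzyloxy)-3-bromo-5-methoxybenzaldehyde
Conditions: BnBr, K2CO3, DMF, 60 °C
Reagents that add atoms: benzyl bromide, BrCc1ccccc1
Why: Williamson ether synthesis protects the phenol as the benzyl ether that survives every later basic, reductive and oxidative step.

Step 11
Reactants: 16 4-(benzyloxy)-3-bromo-5-methoxybenzaldehyde, 17 dimethyl succinate
Product: 18 (3E)-4-[4-(benzyloxy)-3-bromo-5-methoxyphenyl]-3-(methoxycarbonyl)but-3-enoic acid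
Conditions: NaOMe (2 equiv), MeOH, reflux; then 1 M HCl
Reagents that add atoms: none
Why: The Stobbe condensation (aldol addition, lactonisation, eliminative ring opening) should give the E arylidene succinic half-ester with the acid and ester already differentiated.

Step 12
Reactants: 18 (3E)-4-[4-(benzyloxy)-3-bromo-5-methoxyphenyl]-3-(methoxycarbonyl)but-3-enoic acid
Product: 19 (3R)-4-[4-(benzyloxy)-3-bromo-5-methoxyphenyl]-3-(methoxycarbonyl)butanoic acid
Conditions: H2 (5 bar), [Rh(cod)((S,S)-Et-DuPHOS)]BF4 (1 mol %), NaOMe (0.1 equiv), MeOH, 25 °C; then dilute HCl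
Reagents that add atoms: none
Why: In this rhodium–bisphosphine asymmetric hydrogenation of an itaconate-type half-ester, the carboxylate and the alkene chelate rhodium and the ligand selects the alkene face, which sets the future lactone C4 as R.

Step 13
Reactants: 19 (3R)-4-[4-(benzyloxy)-3-bromo-5-methoxyphenyl]-3-(methoxycarbonyl)butanoic acid
Product: 22 (4R)-4-{[4-(benzyloxy)-3-bromo-5-methoxyphenyl]methyl}oxolan-2-one, via lithium carboxylate 20 (not isolated), via lithium hydroxy carboxylate 21 (not isolated)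
Conditions: LiOH (1.0 equiv), MeOH, 0 °C, then evaporation; LiBH4 (2 equiv), THF, 0 → 25 °C; then 2 M HCl, 25 °C
Reagents that add atoms: none
Why: Lithium borohydride reduces the methyl ester but not the lithium carboxylate (chemoselective ester reduction), and on acidification the γ-hydroxy acid lactonises, which closes the butyrolactone ring with C4 (R) untouched.

Step 14
Reactants: 22 (4R)-4-{[4-(benzyloxy)-3-bromo-5-methoxyphenyl]methyl}oxolan-2-one
Product: 23 (4R)-4-{[4-(benzyloxy)-3-ethenyl-5-methoxyphenyl]methyl}oxolan-2-one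
Conditions: tributyl(vinyl)stannane, Pd(PPh3)4 (5 mol %), toluene, 100 °C
Reagents that add atoms: tributyl(vinyl)stannane, C=C[Sn](CCCC)(CCCC)CCCC
Why: Stille coupling installs the vinyl group under neutral conditions that leave the lactone closed.

Step 15
Reactants: 23 (4R)-4-{[4-(benzyloxy)-3-ethenyl-5-methoxyphenyl]methyl}oxolan-2-one
Product: 24 (4R)-4-({4-(benzyloxy)-3-methoxy-5-[(1E)-3-(4,4,5,5-tetramethyl-1,3,2-dioxaborolan-2-yl)prop-1-en-1-yl]phenyl}methyl)oxolan-2-one
Conditions: allylboronic acid pinacol ester (3 equiv), second-generation Hoveyda–Grubbs catalyst RuCl2(H2IMes)(=CH-C6H4-2-OiPr) (5 mol %), CH2Cl2, 40 °C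
Reagents that add atoms: allylboronic acid pinacol ester, C=CCB1OC(C)(C)C(C)(C)O1
Why: Olefin cross-metathesis as in step 3 should give the E γ-aryl allylboronate, the lactone being inert to the ruthenium carbene.

Step 16
Reactants: 24 (4R)-4-({4-(benzyloxy)-3-methoxy-5-[(1E)-3-(4,4,5,5-tetramethyl-1,3,2-dioxaborolan-2-yl)prop-1-en-1-yl]phenyl}methyl)oxolan-2-one, 5 4-(benzyloxy)-3-methoxybenzaldehyde
Product: 26 (4R)-4-({4-(benzyloxy)-3-[(1S,2R)-1-[4-(benzyloxy)-3-methoxyphenyl]-1-hydroxybut-3-en-2-yl]-5-methoxyphenyl}methyl)oxolan-2-one, via homoallyl borate 25 (not isolated)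
Conditions: 24 (1.1 equiv), 5 (1.0 equiv), (S)-TRIP (5 mol %), 4 Å molecular sieves, toluene, −30 °C; aqueous NaHCO3 work-up
Reagents that add atoms: none
Why: Chiral phosphoric acid-catalysed allylboration as in step 4: the acid selects the Si face of the aldehyde (carbinol carbon S), the E geometry passes through the chair transition state into the anti relation at the adjacent carbon, and the benzyloxy-substituted ring has no leaving group, so the reaction stops at the alcohol once the borate is hydrolysed.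

Step 17
Reactants: 26 (4R)-4-({4-(benzyloxy)-3-[(1S,2R)-1-[4-(benzyloxy)-3-methoxyphenyl]-1-hydroxybut-3-en-2-yl]-5-methoxyphenyl}methyl)oxolan-2-one
Product: 28 (4R)-4-({4-(benzyloxy)-3-[(1S,2S)-1-[4-(benzyloxy)-3-methoxyphenyl]-1,3-dihydroxypropan-2-yl]-5-methoxyphenyl}methyl)oxolan-2-one, via secondary ozonide 27 (not isolated)
Conditions: O3, CH2Cl2, −78 °C (to first persistent blue); then MeOH, NaBH4, −78 → 0 °C
Reagents that add atoms: ozone, [O-][O+]=O
Why: Ozonolysis with direct borohydride reduction of the ozonide turns the vinyl group into the hydroxymethyl group without letting the epimerisable α-aryl aldehyde accumulate, so the anti relation is kept.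

Step 18
Reactants: 28 (4R)-4-({4-(benzyloxy)-3-[(1S,2S)-1-[4-(benzyloxy)-3-methoxyphenyl]-1,3-dihydroxypropan-2-yl]-5-methoxyphenyl}methyl)oxolan-2-one
Product: 29 (4R)-4-({4-(benzyloxy)-3-[(1S,2S)-1-[4-(benzyloxy)-3-methoxyphenyl]-1,3-bis[(tert-butyldimethylsilyl)oxy]propan-2-yl]-5-methoxyphenyl}methyl)oxolan-2-one
Conditions: TBSOTf (2.5 equiv), 2,6-lutidine, CH2Cl2, 0 °C
Reagents that add atoms: tert-butyldimethylsilyl trifluoromethanesulfonate, CC(C)(C)[Si](C)(C)OS(=O)(=O)C(F)(F)F
Why: Silyl ether formation with the triflate caps the primary and the hindered benzylic secondary hydroxyl so that only the lactone α-position is deprotonated in step 19.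

Step 19
Reactants: 29 (4R)-4-({4-(benzyloxy)-3-[(1S,2S)-1-[4-(benzyloxy)-3-methoxyphenyl]-1,3-bis[(tert-butyldimethylsilyl)oxy]propan-2-yl]-5-methoxyphenyl}methyl)oxolan-2-one, 14 (2S,3R)-2-[4-(benzyloxy)-3-methoxyphenyl]-5-(bromomethyl)-3-{[(tert-butyldimethylsilyl)oxy]methyl}-7-methoxy-2,3-dihydro-1-benzofuran
Product: 31 (3R,4R)-3-{[(2S,3R)-2-[4-(benzyloxy)-3-methoxyphenyl]-3-{[(tert-butyldimethylsilyl)oxy]methyl}-7-methoxy-2,3-dihydro-1-benzofuran-5-yl]methyl}-4-({4-(benzyloxy)-3-[(1S,2S)-1-[4-(benzyloxy)-3-methoxyphenyl]-1,3-bis[(tert-butyldimethylsilyl)oxy]propan-2-yl]-5-methoxyphenyl}methyl)oxolan-2-one, via lithium enolate 30 (not isolated)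
Conditions: LiN(SiMe3)2 (1.1 equiv), THF, −78 °C; then 14 (1.2 equiv), DMPU, −78 → −30 °C
Reagents that add atoms: none
Why: In this alkylation of the lactone lithium enolate, the benzylic bromide approaches the enolate face opposite the C4 substituent (1,2-induction), which should set C3 as R, trans to C4.

Step 20
Reactants: 31 the fully protected lactone of step 19
Product: 32 (3R,4R)-3-{[(2S,3R)-2-[4-(benzyloxy)-3-methoxyphenyl]-3-(hydroxymethyl)-7-methoxy-2,3-dihydro-1-benzofuran-5-yl]methyl}-4-({4-(benzyloxy)-3-[(1S,2S)-1-[4-(benzyloxy)-3-methoxyphenyl]-1,3-dihydroxypropan-2-yl]-5-methoxyphenyl}methyl)oxolan-2-one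
Conditions: Bu4NF (4 equiv), AcOH (4 equiv), THF, 0 → 40 °C
Reagents that add atoms: none
Why: Fluoride-mediated desilylation, buffered with acetic acid so that the lactone and its α-centre do not meet free alkoxide, frees the three aliphatic hydroxyls.

Step 21
Reactants: 32 the tris(benzyl ether) triol of step 20
Product: 33 (3R,4R)-3-{[(2S,3R)-2-(4-hydroxy-3-methoxyphenyl)-3-(hydroxymethyl)-7-methoxy-2,3-dihydro-1-benzofuran-5-yl]methyl}-4-({3-[(1S,2S)-1,3-dihydroxy-1-(4-hydroxy-3-methoxyphenyl)propan-2-yl]-4-hydroxy-5-methoxyphenyl}methyl)oxolan-2-one (CNP0199264.2)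
Conditions: H2 (1 atm), Pd/C (10 wt % Pd), EtOAc–EtOH, 25 °C, stopped at full debenzylation
Reagents that add atoms: none
Why: Catalytic hydrogenolysis cleaves the three aryl benzyl ethers under neutral conditions, under which the secondary benzylic alcohol and the benzylic C2–O1 bond of the dihydrofuran are expected to persist.

**Compound list**

1 | methyl 4-fluoro-3-methoxybenzoate | COC(=O)c1ccc(F)c(OC)c1 | starting material
2 | methyl 4-fluoro-3-methoxy-5-(4,4,5,5-tetramethyl-1,3,2-dioxaborolan-2-yl)benzoate | COC(=O)c1cc(OC)c(F)c(c1)B1OC(C)(C)C(C)(C)O1 | intermediate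
3 | methyl 3-ethenyl-4-fluoro-5-methoxybenzoate | COC(=O)c1cc(OC)c(F)c(C=C)c1 | intermediate
4 | methyl 4-fluoro-3-methoxy-5-[(1E)-3-(4,4,5,5-tetramethyl-1,3,2-dioxaborolan-2-yl)prop-1-en-1-yl]benzoate | COC(=O)c1cc(OC)c(F)c(/C=C/CB2OC(C)(C)C(C)(C)O2)c1 | intermediate
5 | 4-(benzyloxy)-3-methoxybenzaldehyde | O=Cc1ccc(OCc2ccccc2)c(OC)c1 | starting material
6 | methyl 3-[(1S,2R)-1-[4-(benzyloxy)-3-methoxyphenyl]-1-[(4,4,5,5-tetramethyl-1,3,2-dioxaborolan-2-yl)oxy]but-3-en-2-yl]-4-fluoro-5-methoxybenzoate (anti) | COc1cc([C@@H](OB2OC(C)(C)C(C)(C)O2)[C@H](C=C)c2cc(C(=O)OC)cc(OC)c2F)ccc1OCc1ccccc1 | intermediate (not isolated)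
7 | methyl (2S,3R)-2-[4-(benzyloxy)-3-methoxyphenyl]-3-ethenyl-7-methoxy-2,3-dihydro-1-benzofuran-5-carboxylate (2,3-cis) | COC(=O)c1cc(OC)c2c(c1)[C@@H](C=C)[C@@H](c1ccc(OCc3ccccc3)c(OC)c1)O2 | intermediate
8 | secondary ozonide of 7: the 3-(1,2,4-trioxolan-3-yl) analogue, C2 and C3 as in 7, both configurations at the trioxolane carbon | COC(=O)c1cc(OC)c2c(c1)[C@@H](C1OCOO1)[C@@H](c1ccc(OCc3ccccc3)c(OC)c1)O2 | intermediate (not isolated)
9 | methyl (2S,3R)-2-[4-(benzyloxy)-3-methoxyphenyl]-3-formyl-7-methoxy-2,3-dihydro-1-benzofuran-5-carboxylate (2,3-cis) | COC(=O)c1cc(OC)c2c(c1)[C@@H](C=O)[C@@H](c1ccc(OCc3ccccc3)c(OC)c1)O2 | intermediate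
10 | methyl (2S,3S)-2-[4-(benzyloxy)-3-methoxyphenyl]-3-formyl-7-methoxy-2,3-dihydro-1-benzofuran-5-carboxylate (2,3-trans) | COC(=O)c1cc(OC)c2c(c1)[C@H](C=O)[C@@H](c1ccc(OCc3ccccc3)c(OC)c1)O2 | intermediate (not isolated)
11 | methyl (2S,3R)-2-[4-(benzyloxy)-3-methoxyphenyl]-3-(hydroxymethyl)-7-methoxy-2,3-dihydro-1-benzofuran-5-carboxylate (2,3-trans) | COC(=O)c1cc(OC)c2c(c1)[C@H](CO)[C@@H](c1ccc(OCc3ccccc3)c(OC)c1)O2 | intermediate
12 | methyl (2S,3R)-2-[4-(benzyloxy)-3-methoxyphenyl]-3-{[(tert-butyldimethylsilyl)oxy]methyl}-7-methoxy-2,3-dihydro-1-benzofuran-5-carboxylate | COC(=O)c1cc(OC)c2c(c1)[C@H](CO[Si](C)(C)C(C)(C)C)[C@@H](c1ccc(OCc3ccccc3)c(OC)c1)O2 | intermediate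
13 | [(2S,3R)-2-[4-(benzyloxy)-3-methoxyphenyl]-3-{[(tert-butyldimethylsilyl)oxy]methyl}-7-methoxy-2,3-dihydro-1-benzofuran-5-yl]methanol | OCc1cc(OC)c2c(c1)[C@H](CO[Si](C)(C)C(C)(C)C)[C@@H](c1ccc(OCc3ccccc3)c(OC)c1)O2 | intermediate
14 | (2S,3R)-2-[4-(benzyloxy)-3-methoxyphenyl]-5-(bromomethyl)-3-{[(tert-butyldimethylsilyl)oxy]methyl}-7-methoxy-2,3-dihydro-1-benzofuran | BrCc1cc(OC)c2c(c1)[C@H](CO[Si](C)(C)C(C)(C)C)[C@@H](c1ccc(OCc3ccccc3)c(OC)c1)O2 | intermediate
15 | 3-bromo-4-hydroxy-5-methoxybenzaldehyde (5-bromovanillin) | O=Cc1cc(OC)c(O)c(Br)c1 | starting material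
16 | 4-(benzyloxy)-3-bromo-5-methoxybenzaldehyde | O=Cc1cc(OC)c(OCc2ccccc2)c(Br)c1 | intermediate
17 | dimethyl succinate | COC(=O)CCC(=O)OC | starting material
18 | (3E)-4-[4-(benzyloxy)-3-bromo-5-methoxyphenyl]-3-(methoxycarbonyl)but-3-enoic acid | COC(=O)/C(CC(=O)O)=C/c1cc(OC)c(OCc2ccccc2)c(Br)c1 | intermediate
19 | (3R)-4-[4-(benzyloxy)-3-bromo-5-methoxyphenyl]-3-(methoxycarbonyl)butanoic acid | COC(=O)[C@@H](CC(=O)O)Cc1cc(OC)c(OCc2ccccc2)c(Br)c1 | intermediate
20 | lithium (3R)-4-[4-(benzyloxy)-3-bromo-5-methoxyphenyl]-3-(methoxycarbonyl)butanoate | [Li+].COC(=O)[C@@H](CC(=O)[O-])Cc1cc(OC)c(OCc2ccccc2)c(Br)c1 | intermediate (not isolated)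
21 | lithium (3R)-4-[4-(benzyloxy)-3-bromo-5-methoxyphenyl]-3-(hydroxymethyl)butanoate | [Li+].OC[C@@H](CC(=O)[O-])Cc1cc(OC)c(OCc2ccccc2)c(Br)c1 | intermediate (not isolated)
22 | (4R)-4-{[4-(benzyloxy)-3-bromo-5-methoxyphenyl]methyl}oxolan-2-one | O=C1C[C@@H](Cc2cc(OC)c(OCc3ccccc3)c(Br)c2)CO1 | intermediate
23 | (4R)-4-{[4-(benzyloxy)-3-ethenyl-5-methoxyphenyl]methyl}oxolan-2-one | O=C1C[C@@H](Cc2cc(OC)c(OCc3ccccc3)c(C=C)c2)CO1 | intermediate
24 | (4R)-4-({4-(benzyloxy)-3-methoxy-5-[(1E)-3-(4,4,5,5-tetramethyl-1,3,2-dioxaborolan-2-yl)prop-1-en-1-yl]phenyl}methyl)oxolan-2-one | O=C1C[C@@H](Cc2cc(OC)c(OCc3ccccc3)c(/C=C/CB3OC(C)(C)C(C)(C)O3)c2)CO1 | intermediate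
25 | pinacol borate of 26: (4R)-4-({4-(benzyloxy)-3-[(1S,2R)-1-[4-(benzyloxy)-3-methoxyphenyl]-1-[(4,4,5,5-tetramethyl-1,3,2-dioxaborolan-2-yl)oxy]but-3-en-2-yl]-5-methoxyphenyl}methyl)oxolan-2-one | COc1cc([C@@H](OB2OC(C)(C)C(C)(C)O2)[C@H](C=C)c2cc(C[C@H]3COC(=O)C3)cc(OC)c2OCc2ccccc2)ccc1OCc1ccccc1 | intermediate (not isolated)
26 | (4R)-4-({4-(benzyloxy)-3-[(1S,2R)-1-[4-(benzyloxy)-3-methoxyphenyl]-1-hydroxybut-3-en-2-yl]-5-methoxyphenyl}methyl)oxolan-2-one (anti) | COc1cc([C@@H](O)[C@H](C=C)c2cc(C[C@H]3COC(=O)C3)cc(OC)c2OCc2ccccc2)ccc1OCc1ccccc1 | intermediate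
27 | secondary ozonide of 26: the vinyl group replaced by 1,2,4-trioxolan-3-yl, other centres as in 26, both configurations at the trioxolane carbon | COc1cc([C@@H](O)[C@H](C2OCOO2)c2cc(C[C@H]3COC(=O)C3)cc(OC)c2OCc2ccccc2)ccc1OCc1ccccc1 | intermediate (not isolated)
28 | (4R)-4-({4-(benzyloxy)-3-[(1S,2S)-1-[4-(benzyloxy)-3-methoxyphenyl]-1,3-dihydroxypropan-2-yl]-5-methoxyphenyl}methyl)oxolan-2-one | COc1cc([C@@H](O)[C@H](CO)c2cc(C[C@H]3COC(=O)C3)cc(OC)c2OCc2ccccc2)ccc1OCc1ccccc1 | intermediate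
29 | (4R)-4-({4-(benzyloxy)-3-[(1S,2S)-1-[4-(benzyloxy)-3-methoxyphenyl]-1,3-bis[(tert-butyldimethylsilyl)oxy]propan-2-yl]-5-methoxyphenyl}methyl)oxolan-2-one | COc1cc([C@@H](O[Si](C)(C)C(C)(C)C)[C@H](CO[Si](C)(C)C(C)(C)C)c2cc(C[C@H]3COC(=O)C3)cc(OC)c2OCc2ccccc2)ccc1OCc1ccccc1 | intermediate
30 | lithium enolate of 29 (lithium 4,5-dihydrofuran-2-olate, C4 R) | COc1cc([C@@H](O[Si](C)(C)C(C)(C)C)[C@H](CO[Si](C)(C)C(C)(C)C)c2cc(C[C@H]3COC(O[Li])=C3)cc(OC)c2OCc2ccccc2)ccc1OCc1ccccc1 | intermediate (not isolated)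
31 | (3R,4R)-3-{[(2S,3R)-2-[4-(benzyloxy)-3-methoxyphenyl]-3-{[(tert-butyldimethylsilyl)oxy]methyl}-7-methoxy-2,3-dihydro-1-benzofuran-5-yl]methyl}-4-({4-(benzyloxy)-3-[(1S,2S)-1-[4-(benzyloxy)-3-methoxyphenyl]-1,3-bis[(tert-butyldimethylsilyl)oxy]propan-2-yl]-5-methoxyphenyl}methyl)oxolan-2-one | COc1cc([C@@H](O[Si](C)(C)C(C)(C)C)[C@H](CO[Si](C)(C)C(C)(C)C)c2cc(C[C@H]3COC(=O)[C@@H]3Cc3cc(OC)c4c(c3)[C@H](CO[Si](C)(C)C(C)(C)C)[C@@H](c3ccc(OCc5ccccc5)c(OC)c3)O4)cc(OC)c2OCc2ccccc2)ccc1OCc1ccccc1 | intermediate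
32 | (3R,4R)-3-{[(2S,3R)-2-[4-(benzyloxy)-3-methoxyphenyl]-3-(hydroxymethyl)-7-methoxy-2,3-dihydro-1-benzofuran-5-yl]methyl}-4-({4-(benzyloxy)-3-[(1S,2S)-1-[4-(benzyloxy)-3-methoxyphenyl]-1,3-dihydroxypropan-2-yl]-5-methoxyphenyl}methyl)oxolan-2-one | COc1cc([C@@H](O)[C@H](CO)c2cc(C[C@H]3COC(=O)[C@@H]3Cc3cc(OC)c4c(c3)[C@H](CO)[C@@H](c3ccc(OCc5ccccc5)c(OC)c3)O4)cc(OC)c2OCc2ccccc2)ccc1OCc1ccccc1 | intermediate
33 | (3R,4R)-3-{[(2S,3R)-2-(4-hydroxy-3-methoxyphenyl)-3-(hydroxymethyl)-7-methoxy-2,3-dihydro-1-benzofuran-5-yl]methyl}-4-({3-[(1S,2S)-1,3-dihydroxy-1-(4-hydroxy-3-methoxyphenyl)propan-2-yl]-4-hydroxy-5-methoxyphenyl}methyl)oxolan-2-one | COc1cc([C@@H](O)[C@H](CO)c2cc(C[C@H]3COC(=O)[C@@H]3Cc3cc(OC)c4c(c3)[C@H](CO)[C@@H](c3ccc(O)c(OC)c3)O4)cc(OC)c2O)ccc1O | target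

**Step count and risks**

Total step count: 21.
Longest linear sequence: 12 steps (steps 1–9 or 10–18, then 19–21).

Steps most likely to fail:

Step 4. The allylboration may be slow or poorly face-selective because the boronate is electron-poor and the aldehyde electron-rich. The base may also move the terminal double bond into conjugation before or after ring closure, or fluoride displacement may stall. The fallback makes the two bonds separately at the ester oxidation level; it sets out from 2 and comes back at 11, replacing steps 2–6. Palladium-catalysed coupling of 2 with tert-butyl bromoacetate (Pd(OAc)2, P(o-tol)3, K3PO4, THF) would give the tert-butyl arylacetate F1. CF3CO2H would free the arylacetic acid F2, and pivaloyl chloride/Et3N followed by (S)-4-benzyloxazolidin-2-one and LiCl would give the N-acyl oxazolidinone F3. An Evans syn aldol addition (Bu2BOTf, iPr2NEt, CH2Cl2, −78 °C, then 5) would give the syn aldol adduct F4, which already has the C2 (S) carbinol and the relative configuration of the trans ring. LiBH4 (MeOH, Et2O, 0 °C) would cleave the auxiliary to the diol F5, so that no retro-aldol path remains. Trityl chloride (Et3N, DMAP) would cap the primary hydroxyl as the primary trityl ether F6. KOtBu in THF would then close the ring by the same SNAr to the trityl-protected trans dihydrobenzofuran F7, and formic acid in ether would remove the trityl group to give 11.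

Step 6. Equilibration of the aldehyde may be accompanied by ring opening through β-elimination of the aryloxide or by aldol self-condensation, or it may stop short of the trans isomer. The fallback moves the epimerisation to the ester oxidation level, where it is well precedented for 2-aryl-2,3-dihydrobenzofuran-3-carboxylates; it sets out from 9 and comes back at 11. Pinnick oxidation (NaClO2, NaH2PO4, 2-methylbut-2-ene, tBuOH–H2O) would give the cis carboxylic acid F8, and Me3SiCHN2 in MeOH–toluene the cis diester F9. NaOMe in MeOH would equilibrate C3 to the trans diester F10. LiBH4 in Et2O at 0 °C should then reduce the aliphatic ester in preference to the electron-rich aryl ester and return 11.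

Step 3. Cross-metathesis may suffer from self-metathesis of the styrene, incomplete E control, and protodeboronation of the allylboronate during chromatography. The fallback builds the allylboron unit by allylic substitution; it sets out from 2 and comes back at 4, so step 2 is not needed. Suzuki–Miyaura coupling of 2 with (E)-3-iodoprop-2-en-1-ol (Pd(PPh3)4, K2CO3, THF–H2O) would give the cinnamyl alcohol F11. Palladium-catalysed borylation of this allylic alcohol with B2pin2 ([Pd(MeCN)4](BF4)2, DMSO–MeOH) through the π-allyl complex should then return the linear E boronate 4.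

Further compounds
F1 | step 4 | methyl 3-(2-tert-butoxy-2-oxoethyl)-4-fluoro-5-methoxybenzoate | COC(=O)c1cc(OC)c(F)c(CC(=O)OC(C)(C)C)c1
F2 | step 4 | [2-fluoro-3-methoxy-5-(methoxycarbonyl)phenyl]acetic acid | COC(=O)c1cc(OC)c(F)c(CC(=O)O)c1
F3 | step 4 | methyl 3-{2-[(4S)-4-benzyl-2-oxo-1,3-oxazolidin-3-yl]-2-oxoethyl}-4-fluoro-5-methoxybenzoate | COC(=O)c1cc(OC)c(F)c(CC(=O)N2[C@@H](Cc3ccccc3)COC2=O)c1
F4 | step 4 | methyl 3-[(1S,2S)-1-[4-(benzyloxy)-3-methoxyphenyl]-3-[(4S)-4-benzyl-2-oxo-1,3-oxazolidin-3-yl]-1-hydroxy-3-oxopropan-2-yl]-4-fluoro-5-methoxybenzoate (syn) | COc1cc([C@@H](O)[C@@H](C(=O)N2[C@@H](Cc3ccccc3)COC2=O)c2cc(C(=O)OC)cc(OC)c2F)ccc1OCc1ccccc1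
F5 | step 4 | methyl 3-[(1S,2R)-1-[4-(benzyloxy)-3-methoxyphenyl]-1,3-dihydroxypropan-2-yl]-4-fluoro-5-methoxybenzoate | COc1cc([C@@H](O)[C@@H](CO)c2cc(C(=O)OC)cc(OC)c2F)ccc1OCc1ccccc1
F6 | step 4 | methyl 3-[(1S,2R)-1-[4-(benzyloxy)-3-methoxyphenyl]-1-hydroxy-3-(triphenylmethoxy)propan-2-yl]-4-fluoro-5-methoxybenzoate | COc1cc([C@@H](O)[C@@H](COC(c2ccccc2)(c2ccccc2)c2ccccc2)c2cc(C(=O)OC)cc(OC)c2F)ccc1OCc1ccccc1
F7 | step 4 | methyl (2S,3R)-2-[4-(benzyloxy)-3-methoxyphenyl]-7-methoxy-3-[(triphenylmethoxy)methyl]-2,3-dihydro-1-benzofuran-5-carboxylate (2,3-trans) | COC(=O)c1cc(OC)c2c(c1)[C@H](COC(c1ccccc1)(c1ccccc1)c1ccccc1)[C@@H](c1ccc(OCc3ccccc3)c(OC)c1)O2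
F8 | step 6 | (2S,3R)-2-[4-(benzyloxy)-3-methoxyphenyl]-7-methoxy-5-(methoxycarbonyl)-2,3-dihydro-1-benzofuran-3-carboxylic acid (2,3-cis) | COC(=O)c1cc(OC)c2c(c1)[C@@H](C(=O)O)[C@@H](c1ccc(OCc3ccccc3)c(OC)c1)O2
F9 | step 6 | dimethyl (2S,3R)-2-[4-(benzyloxy)-3-methoxyphenyl]-7-methoxy-2,3-dihydro-1-benzofuran-3,5-dicarboxylate (2,3-cis) | COC(=O)c1cc(OC)c2c(c1)[C@@H](C(=O)OC)[C@@H](c1ccc(OCc3ccccc3)c(OC)c1)O2
F10 | step 6 | dimethyl (2S,3S)-2-[4-(benzyloxy)-3-methoxyphenyl]-7-methoxy-2,3-dihydro-1-benzofuran-3,5-dicarboxylate (2,3-trans) | COC(=O)c1cc(OC)c2c(c1)[C@H](C(=O)OC)[C@@H](c1ccc(OCc3ccccc3)c(OC)c1)O2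
F11 | step 3 | methyl 4-fluoro-3-[(1E)-3-hydroxyprop-1-en-1-yl]-5-methoxybenzoate | COC(=O)c1cc(OC)c(F)c(/C=C/CO)c1
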